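The benzoic acid ring hides a mirror plane through C1 (CO2H) and C4 (OH): C3 and C5 carry the same prenyl group, and C2–OMe and C6–CH2 occupy twin positions. The route therefore builds the symmetrical 2,6-dimethoxy-4-(methoxymethoxy)-3,5-diprenylbenzoic acid from methyl 2,4,6-trihydroxybenzoate and, in the key step, lets its free carboxylate direct ipso substitution (SNAr) of one of the two equivalent ortho methoxy groups by 2-[4-(methoxymethoxy)phenyl]ethylmagnesium bromide. This single operation forms the ring C6–CH2 bond and leaves the second methoxy group as the C2–OMe of the target, without halide, triflate or catalyst. Acidic removal of both MOM groups completes the synthesis.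

Key step: step 5

Remark: the target has no stereocentre and no stereogenic double bond (both prenyl alkenes end in CMe2), so it is achiral and no step has to control configuration.

Step 1
Reactants: 1 methyl 2,4,6-trihydroxybenzoate; 2 1-bromo-3-methylbut-2-ene (prenyl bromide)
Product: 3 methyl 2,4,6-trihydroxy-3,5-bis(3-methylbut-2-en-1-yl)benzoate
Conditions: 2 (2.1 equiv), 10% aq KOH, 0 °C; then dilute acid
Reagents that add atoms: none
Why: C-alkylation of a phloroglucinol phenoxide (C-prenylation), in which the polyanion of 1 should react at carbon with the allylic bromide in the protic medium, C3 and C5 being its only free ring positions.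

Step 2
Reactants: 3 methyl 2,4,6-trihydroxy-3,5-bis(3-methylbut-2-en-1-yl)benzoate
Product: 4 methyl 2,6-dihydroxy-4-(methoxymethoxy)-3,5-bis(3-methylbut-2-en-1-yl)benzoate
Conditions: MOMCl (1.05 equiv), i-Pr2NEt, CH2Cl2, 0 °C
Reagents that add atoms: chloromethyl methyl ether (MOMCl), COCCl
Why: MOM protection (O-alkylation with a chloromethyl ether), expected at the C4 hydroxyl because it is the most acidic one (para to the ester) and the only one not held in a hydrogen bond to the ester.

Step 3
Reactants: 4 methyl 2,6-dihydroxy-4-(methoxymethoxy)-3,5-bis(3-methylbut-2-en-1-yl)benzoate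
Product: 6 2,6-dimethoxy-4-(methoxymethoxy)-3,5-bis(3-methylbut-2-en-1-yl)benzoic acid, via methyl ester 5 (not isolated)
Conditions: MeI (3 equiv), K2CO3, DMSO, 40 °C; then 6 M aq KOH, 90 °C; cold 1 M HCl to pH 3
Reagents that add atoms: iodomethane, CI; potassium hydroxide, [K+].[OH-]
Why: Williamson O-methylation of both chelated phenols (the dipolar aprotic solvent favours O- over C-methylation) followed in the same flask by saponification of the methyl ester, conditions under which the MOM ether, the aryl methyl ethers and the prenyl groups should persist.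

Step 4
Reactants: 7 4-(2-bromoethyl)phenol
Product: 8 1-(2-bromoethyl)-4-(methoxymethoxy)benzene
Conditions: MOMCl, i-Pr2NEt, CH2Cl2, 0 °C to rt
Reagents that add atoms: chloromethyl methyl ether (MOMCl), COCCl
Why: MOM protection of a phenol under an amine base, mild enough that phenoxide-triggered loss of the β-bromide (spirocyclisation or elimination) should not compete.

Step 5
Reactants: 6 2,6-dimethoxy-4-(methoxymethoxy)-3,5-bis(3-methylbut-2-en-1-yl)benzoic acid; 8 1-(2-bromoethyl)-4-(methoxymethoxy)benzene
Product: 10 2-methoxy-4-(methoxymethoxy)-6-{2-[4-(methoxymethoxy)phenyl]ethyl}-3,5-bis(3-methylbut-2-en-1-yl)benzoic acid, via arylethyl Grignard reagent 9 (not isolated)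
Conditions: 8 (3.5 equiv), Mg, I2 (cat.), THF, 45 °C; then 6, THF, 0 °C to 65 °C; aq NH4Cl, then cold 1 M HCl to pH 3
Reagents that add atoms: none
Why: Magnesium insertion turns 8 into Grignard reagent 9; its first equivalent deprotonates 6, and a further equivalent, bound through magnesium to the carboxylate and the neighbouring methoxy oxygen, delivers its alkyl group to the methoxy-bearing ring carbon to give a dearomatised σ-adduct (a magnesium ene-diolate) that expels methoxide and rearomatises (addition–elimination). The closest known reaction type is the carboxylate-directed nucleophilic aromatic substitution of unprotected ortho-methoxybenzoic acids by Grignard and organolithium reagents, the free-acid counterpart of the Meyers oxazoline SNAr. No ring is closed and no stereocentre is formed. The step needs ipso substitution in preference to addition at the carboxylate and to a second substitution: the carboxylate carbon is anionic and flanked by two ortho substituents, the two methoxy groups are related by the mirror plane through C1 and C4 so that either gives the same product, and after the first exchange the remaining methoxy group sits beside a more crowded carboxylate and should react more slowly. The C4 OMOM group and the second methoxy group are meta to the attacked carbon, on positions that carry no negative charge in the σ-adduct, so these donors should not switch the substitution off, and the prenyl alkenes and both MOM acetals are inert to the Grignard reagent.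

Step 6
Reactants: 10 2-methoxy-4-(methoxymethoxy)-6-{2-[4-(methoxymethoxy)phenyl]ethyl}-3,5-bis(3-methylbut-2-en-1-yl)benzoic acid
Product: 11 4-hydroxy-2-[2-(4-hydroxyphenyl)ethyl]-6-methoxy-3,5-bis(3-methylbut-2-en-1-yl)benzoic acid (CNP0254933.0)
Conditions: 2 M aq HCl–MeOH (1:4), 35 °C
Reagents that add atoms: none
Why: Acid-catalysed acetal cleavage (MOM deprotection by transacetalisation to methanol) should free both phenols, while the doubly ortho-substituted acid resists Fischer esterification and the dilute acid at mild temperature should neither cyclise a prenyl group onto the C4 phenol nor cause protodecarboxylation.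

Compound list
1 | methyl 2,4,6-trihydroxybenzoate | COC(=O)c1c(O)cc(O)cc1O | starting material
2 | 1-bromo-3-methylbut-2-ene (prenyl bromide) | CC(C)=CCBr | starting material
3 | methyl 2,4,6-trihydroxy-3,5-bis(3-methylbut-2-en-1-yl)benzoate | COC(=O)c1c(O)c(CC=C(C)C)c(O)c(CC=C(C)C)c1O | intermediate
4 | methyl 2,6-dihydroxy-4-(methoxymethoxy)-3,5-bis(3-methylbut-2-en-1-yl)benzoate | COCOc1c(CC=C(C)C)c(O)c(C(=O)OC)c(O)c1CC=C(C)C | intermediate
5 | methyl 2,6-dimethoxy-4-(methoxymethoxy)-3,5-bis(3-methylbut-2-en-1-yl)benzoate | COCOc1c(CC=C(C)C)c(OC)c(C(=O)OC)c(OC)c1CC=C(C)C | intermediate (not isolated)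
6 | 2,6-dimethoxy-4-(methoxymethoxy)-3,5-bis(3-methylbut-2-en-1-yl)benzoic acid | COCOc1c(CC=C(C)C)c(OC)c(C(=O)O)c(OC)c1CC=C(C)C | intermediate
7 | 4-(2-bromoethyl)phenol | Oc1ccc(CCBr)cc1 | starting material
8 | 1-(2-bromoethyl)-4-(methoxymethoxy)benzene | COCOc1ccc(CCBr)cc1 | intermediate
9 | {2-[4-(methoxymethoxy)phenyl]ethyl}magnesium bromide | COCOc1ccc(CC[Mg]Br)cc1 | intermediate (not isolated)
10 | 2-methoxy-4-(methoxymethoxy)-6-{2-[4-(methoxymethoxy)phenyl]ethyl}-3,5-bis(3-methylbut-2-en-1-yl)benzoic acid | COCOc1ccc(CCc2c(C(=O)O)c(OC)c(CC=C(C)C)c(OCOC)c2CC=C(C)C)cc1 | intermediate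
11 | 4-hydroxy-2-[2-(4-hydroxyphenyl)ethyl]-6-methoxy-3,5-bis(3-methylbut-2-en-1-yl)benzoic acid | COc1c(CC=C(C)C)c(O)c(CC=C(C)C)c(CCc2ccc(O)cc2)c1C(=O)O | target

Total step count: 6. Longest linear sequence: 5 steps (steps 1, 2, 3, 5 and 6).

Steps most likely to fail

Step 5. Addition of the Grignard reagent to the methoxy-bearing carbon may be too slow, because that carbon is shielded by the carboxylate on one side and a prenyl group on the other and lies in an electron-rich ring. The reagent would then only deprotonate the acid or, on forcing, add to the carboxylate or exchange both methoxy groups. The fallback forms the same aryl–CH2 bond by cross-coupling instead of SNAr; it sets out from 4 and comes back to the route at 10. Mono-O-methylation of 4 (MeI 1.05 equiv, K2CO3, acetone, rt; the second hydroxyl stays locked in a hydrogen bond to the ester carbonyl) should give methyl 2-hydroxy-6-methoxy-4-(methoxymethoxy)-3,5-bis(3-methylbut-2-en-1-yl)benzoate F1. Triflation (Tf2O, pyridine, CH2Cl2, 0 °C) should give methyl 2-methoxy-4-(methoxymethoxy)-3,5-bis(3-methylbut-2-en-1-yl)-6-(trifluoromethanesulfonyloxy)benzoate F2. Zinc insertion into 8 (Zn dust, LiCl, THF, 40 °C) should give {2-[4-(methoxymethoxy)phenyl]ethyl}zinc bromide F3. Negishi coupling of F2 with F3 (Pd(OAc)2, SPhos, THF, 60 °C) should give methyl 2-methoxy-4-(methoxymethoxy)-6-{2-[4-(methoxymethoxy)phenyl]ethyl}-3,5-bis(3-methylbut-2-en-1-yl)benzoate F4. Saponification of F4 (KOH, DMSO–H2O, 90 °C) should then give 10.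

Step 1. Alkylation may run past the diprenyl stage (geminal C-prenylation with loss of aromaticity), go to oxygen, or stop after one prenyl group, so that 3 is only one component of a mixture. The fallback replaces phenoxide alkylation by three directed ortho-metalations. It sets out from 2, which stays the prenyl source, and from commercial 3,5-dimethoxyphenol F5, and it comes back to the route at 6, bypassing steps 1 to 3. MOM protection (MOMCl, i-Pr2NEt, CH2Cl2) should give 1,3-dimethoxy-5-(methoxymethoxy)benzene F6. n-BuLi in THF at 0 °C should lithiate between the OMOM and an OMe group, the acetal being the stronger director, to give [2,4-dimethoxy-6-(methoxymethoxy)phenyl]lithium F7, and alkylation with 2 should give 1,5-dimethoxy-3-(methoxymethoxy)-2-(3-methylbut-2-en-1-yl)benzene F8. A second lithiation on the other side of the OMOM group should give [4,6-dimethoxy-2-(methoxymethoxy)-3-(3-methylbut-2-en-1-yl)phenyl]lithium F9, and alkylation with 2 should give 1,5-dimethoxy-3-(methoxymethoxy)-2,4-bis(3-methylbut-2-en-1-yl)benzene F10. The only ring hydrogen left lies between the two methoxy groups, so a third lithiation (n-BuLi, TMEDA, THF) should give [2,6-dimethoxy-4-(methoxymethoxy)-3,5-bis(3-methylbut-2-en-1-yl)phenyl]lithium F11, and a CO2 quench should give 6.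

Step 3. Hydroxide may fail to reach the ester carbonyl, which is shielded by two ortho methoxy groups that are themselves pressed inward by the prenyl groups, and long heating with strong base may move the prenyl double bonds. The fallback cleaves the ester at the methyl carbon instead of at the carbonyl; it sets out from 5, now isolated after the methylation, and comes back to the route at 6. Lithium propane-1-thiolate in DMPU at rt should remove the ester methyl group by SN2 dealkylation, which is insensitive to shielding of the carbonyl and should leave aryl methyl ethers, the MOM ether and the alkenes alone; cold acidification then gives 6. This fallback makes no new compound (F0).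

Further compounds
F1 | step 5 | methyl 2-hydroxy-6-methoxy-4-(methoxymethoxy)-3,5-bis(3-methylbut-2-en-1-yl)benzoate | COCOc1c(CC=C(C)C)c(O)c(C(=O)OC)c(OC)c1CC=C(C)C
F2 | step 5 | methyl 2-methoxy-4-(methoxymethoxy)-3,5-bis(3-methylbut-2-en-1-yl)-6-(trifluoromethanesulfonyloxy)benzoate | COCOc1c(CC=C(C)C)c(OS(=O)(=O)C(F)(F)F)c(C(=O)OC)c(OC)c1CC=C(C)C
F3 | step 5 | {2-[4-(methoxymethoxy)phenyl]ethyl}zinc bromide | COCOc1ccc(CC[Zn]Br)cc1
F4 | step 5 | methyl 2-methoxy-4-(methoxymethoxy)-6-{2-[4-(methoxymethoxy)phenyl]ethyl}-3,5-bis(3-methylbut-2-en-1-yl)benzoate | COCOc1ccc(CCc2c(C(=O)OC)c(OC)c(CC=C(C)C)c(OCOC)c2CC=C(C)C)cc1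
F5 | step 1 | 3,5-dimethoxyphenol | COc1cc(O)cc(OC)c1
F6 | step 1 | 1,3-dimethoxy-5-(methoxymethoxy)benzene | COCOc1cc(OC)cc(OC)c1
F7 | step 1 | [2,4-dimethoxy-6-(methoxymethoxy)phenyl]lithium | COCOc1cc(OC)cc(OC)c1[Li]
F8 | step 1 | 1,5-dimethoxy-3-(methoxymethoxy)-2-(3-methylbut-2-en-1-yl)benzene | COCOc1cc(OC)cc(OC)c1CC=C(C)C
F9 | step 1 | [4,6-dimethoxy-2-(methoxymethoxy)-3-(3-methylbut-2-en-1-yl)phenyl]lithium | COCOc1c([Li])c(OC)cc(OC)c1CC=C(C)C
F10 | step 1 | 1,5-dimethoxy-3-(methoxymethoxy)-2,4-bis(3-methylbut-2-en-1-yl)benzene | COCOc1c(CC=C(C)C)c(OC)cc(OC)c1CC=C(C)C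
F11 | step 1 | [2,6-dimethoxy-4-(methoxymethoxy)-3,5-bis(3-methylbut-2-en-1-yl)phenyl]lithium | COCOc1c(CC=C(C)C)c(OC)c([Li])c(OC)c1CC=C(C)C
F0 | step 3 | none | none
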